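The plan cuts the aryl–alkyl bond C3–C3a of the dihydrobenzofuran. The key step is a 5-exo-trig cyclisation of an aryl radical, generated at C3a of ring A from an ortho-iodoaryl ether, onto a (Z)-enol isovalerate. In one operation it closes the furan ring (O1, C2, C3, C3a, C7a), sets C3 trans to the existing stereocentre C2 through allylic 1,3-strain, and delivers the finished CH2–O–isovaleryl side chain, because the exocyclic carbon of the closure is the oxygen-bearing enol carbon. The feature exploited is the acyloxymethyl group on C3 next to the benzylic aryl ether carbon C2. The precursor is an enantioenriched 1-arylpropargyl 2-iodoaryl ether after hydroacyloxylation of its alkyne.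

Key step: step 5

Remark: the target is read as the trans (2R,3S) isomer in benzofuran numbering; ring A is the benzo ring of the benzofuran and ring B is the 4-hydroxy-3-methoxyphenyl ring on C2.

Step 1
Reactants: 1 vanillin
Product: 2 4-{[tert-butyl(dimethyl)silyl]oxy}-3-methoxybenzaldehyde
Conditions: TBSCl, imidazole, DMF, rt
Reagents that add atoms: tert-butyldimethylsilyl chloride, CC(C)(C)[Si](C)(C)Cl
Why: Imidazole-assisted O-silylation of the phenol should give a fluoride-labile aryl silyl ether that tolerates the Grignard, copper, ruthenium, radical and Wittig steps.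

Step 2
Reactants: 2 4-{[tert-butyl(dimethyl)silyl]oxy}-3-methoxybenzaldehyde
Product: 4 rac-1-(4-{[tert-butyl(dimethyl)silyl]oxy}-3-methoxyphenyl)prop-2-yn-1-yl acetate, via bromomagnesium alkoxide 3 (not isolated)
Conditions: HC≡CMgBr, THF, 0 °C; then Ac2O, 0 °C to rt
Reagents that add atoms: ethynylmagnesium bromide, C#C[Mg]Br; acetic anhydride, CC(=O)OC(C)=O
Why: 1,2-Addition of the alkynyl Grignard reagent to the aldehyde and O-acylation of the magnesium alkoxide in the same flask should give the ionisable propargylic ester; the centre is racemic and is erased in step 3.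

Step 3
Reactants: 4 rac-1-(4-{[tert-butyl(dimethyl)silyl]oxy}-3-methoxyphenyl)prop-2-yn-1-yl acetate; 5 5-iodovanillin (4-hydroxy-3-iodo-5-methoxybenzaldehyde)
Product: 6 4-{[(1R)-1-(4-{[tert-butyl(dimethyl)silyl]oxy}-3-methoxyphenyl)prop-2-yn-1-yl]oxy}-3-iodo-5-methoxybenzaldehyde
Conditions: (CuOTf)2·C6H6 (5 mol%), chiral pybox ligand (10 mol%, the antipode that gives the R ether), i-Pr2NEt, THF, −10 °C
Reagents that add atoms: none
Why: Copper-catalysed enantioselective propargylic etherification, in which the copper acetylide of 4 expels acetate to a ligand-bound copper allenylidene and the phenoxide of 5 adds to its γ-carbon on the face left open by the pybox ligand, which sets C2 as R; both racemic enantiomers of 4 converge on the same planar intermediate, and the sense of induction for a given ligand antipode is to be confirmed on the first sample.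

Step 4
Reactants: 6 the (R)-propargylic aryl ether; 7 3-methylbutanoic acid (isovaleric acid)
Product: 8 (1Z,3R)-3-(4-{[tert-butyl(dimethyl)silyl]oxy}-3-methoxyphenyl)-3-(4-formyl-2-iodo-6-methoxyphenoxy)prop-1-en-1-yl 3-methylbutanoate
Conditions: [RuCl2(p-cymene)]2 (1 mol%), P(4-ClC6H4)3, DMAP, toluene, 60 °C
Reagents that add atoms: none
Why: Ruthenium-catalysed anti-Markovnikov hydro-oxycarbonylation of a terminal alkyne, in which the carboxylate adds to the α-carbon of a ruthenium vinylidene and protonolysis of the alkenyl ruthenium species gives the (Z)-enol ester; the stereocentre is not touched.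

Step 5
Reactants: 8 the (Z)-enol isovalerate
Product: 9 [(2R,3S)-2-(4-{[tert-butyl(dimethyl)silyl]oxy}-3-methoxyphenyl)-5-formyl-7-methoxy-2,3-dihydro-1-benzofuran-3-yl]methyl 3-methylbutanoate
Conditions: Bu3SnH (slow addition), Et3B/air, toluene (0.02 M), 0 °C to rt
Reagents that add atoms: none
Why: The tributyltin radical abstracts iodine from C3a, the σ-aryl radical adds to the proximal enol carbon (the future C3), and the resulting α-acyloxyalkyl radical takes hydrogen from Bu3SnH, which carries the chain. The closest known reaction type is the tin hydride mediated aryl radical cyclisation of ortho-halophenyl allyl ethers to 3-substituted 2,3-dihydrobenzofurans. The furan ring closes in the 5-exo-trig mode; 6-endo attack at the ester-bearing carbon is disfavoured by that substituent and by the geometry of aryl radical closure. The new stereocentre C3 is controlled by C2: in the Z-alkene the C2–H bond must lie in the alkene plane to avoid allylic 1,3-strain with the cis acyloxy group, so the tether oxygen and ring B sit on opposite faces, and attack from the oxygen face should place the acyloxymethyl group trans to ring B (2R,3S). The step needs ring closure to outrun direct reduction of the aryl radical and six-membered closure onto ring B, which the very fast 5-exo closure of 2-(allyloxy)phenyl radicals and a low stationary tin hydride concentration should secure. The aldehyde, aryl silyl ether and ester should be inert to the chain at this temperature.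

Step 6
Reactants: 9 the 5-formyl dihydrobenzofuran ester
Product: 10 [(2R,3S)-2-(4-{[tert-butyl(dimethyl)silyl]oxy}-3-methoxyphenyl)-7-methoxy-5-[(1E)-3-oxoprop-1-en-1-yl]-2,3-dihydro-1-benzofuran-3-yl]methyl 3-methylbutanoate
Conditions: Ph3P=CHCHO (1.3 equiv), toluene, 80 °C
Reagents that add atoms: (triphenylphosphoranylidene)acetaldehyde, O=CC=P(c1ccccc1)(c1ccccc1)c1ccccc1
Why: Wittig reaction with a formyl-stabilised ylide should give the (E)-enal from the only reactive carbonyl group, the aryl aldehyde, without touching the ester or the stereocentres.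

Step 7
Reactants: 10 the silyl-protected enal
Product: 11 [(2R,3S)-2-(4-hydroxy-3-methoxyphenyl)-7-methoxy-5-[(1E)-3-oxoprop-1-en-1-yl]-2,3-dihydro-1-benzofuran-3-yl]methyl 3-methylbutanoate (CNP0272976.1)
Conditions: TBAF, AcOH, THF, 0 °C
Reagents that add atoms: none
Why: Fluoride-induced cleavage of the aryl silyl ether, buffered with acetic acid so that the phenoxide attacks neither the enal nor the primary ester, should release the target.

Compound list
1 | vanillin (4-hydroxy-3-methoxybenzaldehyde) | COc1cc(C=O)ccc1O | starting material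
2 | 4-{[tert-butyl(dimethyl)silyl]oxy}-3-methoxybenzaldehyde | COc1cc(C=O)ccc1O[Si](C)(C)C(C)(C)C | intermediate
3 | bromomagnesium 1-(4-{[tert-butyl(dimethyl)silyl]oxy}-3-methoxyphenyl)prop-2-yn-1-olate (racemic, not isolated) | C#CC(O[Mg]Br)c1ccc(O[Si](C)(C)C(C)(C)C)c(OC)c1 | intermediate
4 | rac-1-(4-{[tert-butyl(dimethyl)silyl]oxy}-3-methoxyphenyl)prop-2-yn-1-yl acetate | CC(=O)OC(C#C)c1ccc(O[Si](C)(C)C(C)(C)C)c(OC)c1 | intermediate
5 | 5-iodovanillin (4-hydroxy-3-iodo-5-methoxybenzaldehyde) | COc1cc(C=O)cc(I)c1O | starting material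
6 | 4-{[(1R)-1-(4-{[tert-butyl(dimethyl)silyl]oxy}-3-methoxyphenyl)prop-2-yn-1-yl]oxy}-3-iodo-5-methoxybenzaldehyde | C#C[C@@H](Oc1c(I)cc(C=O)cc1OC)c1ccc(O[Si](C)(C)C(C)(C)C)c(OC)c1 | intermediate
7 | 3-methylbutanoic acid (isovaleric acid) | CC(C)CC(=O)O | starting material
8 | (1Z,3R)-3-(4-{[tert-butyl(dimethyl)silyl]oxy}-3-methoxyphenyl)-3-(4-formyl-2-iodo-6-methoxyphenoxy)prop-1-en-1-yl 3-methylbutanoate | CC(C)CC(=O)O/C=C\[C@@H](Oc1c(I)cc(C=O)cc1OC)c1ccc(O[Si](C)(C)C(C)(C)C)c(OC)c1 | intermediate
9 | [(2R,3S)-2-(4-{[tert-butyl(dimethyl)silyl]oxy}-3-methoxyphenyl)-5-formyl-7-methoxy-2,3-dihydro-1-benzofuran-3-yl]methyl 3-methylbutanoate | COc1cc([C@@H]2Oc3c(OC)cc(C=O)cc3[C@H]2COC(=O)CC(C)C)ccc1O[Si](C)(C)C(C)(C)C | intermediate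
10 | [(2R,3S)-2-(4-{[tert-butyl(dimethyl)silyl]oxy}-3-methoxyphenyl)-7-methoxy-5-[(1E)-3-oxoprop-1-en-1-yl]-2,3-dihydro-1-benzofuran-3-yl]methyl 3-methylbutanoate | COc1cc([C@@H]2Oc3c(OC)cc(/C=C/C=O)cc3[C@H]2COC(=O)CC(C)C)ccc1O[Si](C)(C)C(C)(C)C | intermediate
11 | [(2R,3S)-2-(4-hydroxy-3-methoxyphenyl)-7-methoxy-5-[(1E)-3-oxoprop-1-en-1-yl]-2,3-dihydro-1-benzofuran-3-yl]methyl 3-methylbutanoate | COc1cc([C@@H]2Oc3c(OC)cc(/C=C/C=O)cc3[C@H]2COC(=O)CC(C)C)ccc1O | target

Total step count: 7. Longest linear sequence: 7 steps (1 to 11).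

Steps most likely to fail

Step 3. The phenoxide of 5 is flanked by two ortho substituents and weakened by the para formyl group, so its capture of the copper allenylidene may be slow. Uncatalysed ionisation of the electron-rich acetate would then compete and lower conversion or enantiomeric purity. The fallback makes the ether bond on a pre-formed stereocentre. It sets out from 2. Addition of trimethylsilylacetylene under Me2Zn and a ProPhenol ligand in toluene (the ligand antipode that gives the required carbinol) should give the silylated propargylic alcohol F1. Brief treatment with catalytic K2CO3 in MeOH at 0 °C should remove only the C-silyl group and give the (S)-propargylic alcohol F2. A Mitsunobu reaction of F2 with phenol 5 (PPh3, DIAD, toluene, −20 °C) should invert the carbinol centre and comes back to the route at 6.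

Step 4. The ruthenium vinylidene carries an aryloxide on a benzylic, propargylic carbon, which may be lost to give an allenylidene. The acid may also add at the internal alkyne carbon. The fallback puts the oxygen on after ring closure. It sets out from 6. Semi-hydrogenation (Pd/CaCO3 poisoned with Pb(OAc)2, quinoline, H2, EtOAc) should give the (R)-allyl aryl ether F3. Bu3SnH and TEMPO in benzene at 60 °C should close the same C3–C3a bond by 5-exo aryl radical cyclisation and trap the primary radical as the alkoxyamine F4. Zn in AcOH–THF–H2O should cleave the N–O bond to the hydroxy aldehyde F5. Isovaleryl chloride and pyridine in CH2Cl2 at 0 °C then come back to the route at 9.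

Step 5. The facial selectivity at the enol ester may be insufficient and give the cis-2,3 isomer. The doubly oxygenated allylic ether may also ionise and transpose before the radical closes. The fallback closes the ring at the C2–C3 bond and sets C3 under thermodynamic control. It sets out from 2 and 5. NaBH4 in MeOH should reduce 2 to the benzyl alcohol F6. Mitsunobu etherification with 5 (PPh3, DIAD, THF) should give the aryl benzyl ether F7. Coupling of the aryl iodide with methyl diazoacetate (Pd(PPh3)4, Ag2CO3, Et3N, toluene, rt) should give the aryldiazoacetate F8. Rh2(PTTL)4, dirhodium tetrakis(N-phthaloyl-tert-leucinate) in the antipode that gives 2R, should effect carbenoid insertion into the benzylic ether C–H bond and give the cis ester F9. DBU in toluene should equilibrate C3 to the trans ester F10. Reduction with i-Bu2AlH at −78 °C should take ester and aldehyde to the diol F11. MnO2 in CH2Cl2 should reoxidise only the benzylic alcohol and give the hydroxy aldehyde F5 described under the fallback for step 4. Acylation as there comes back to the route at 9.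

Further compounds
F1 | step 3 | (1R)-1-(4-{[tert-butyl(dimethyl)silyl]oxy}-3-methoxyphenyl)-3-(trimethylsilyl)prop-2-yn-1-ol (R by the sequence rules because the silylalkynyl group outranks the aryl group; same spatial arrangement as F2) | C[Si](C)(C)C#C[C@H](O)c1ccc(O[Si](C)(C)C(C)(C)C)c(OC)c1
F2 | step 3 | (1S)-1-(4-{[tert-butyl(dimethyl)silyl]oxy}-3-methoxyphenyl)prop-2-yn-1-ol | C#C[C@H](O)c1ccc(O[Si](C)(C)C(C)(C)C)c(OC)c1
F3 | step 4 | 4-{[(1R)-1-(4-{[tert-butyl(dimethyl)silyl]oxy}-3-methoxyphenyl)prop-2-en-1-yl]oxy}-3-iodo-5-methoxybenzaldehyde | C=C[C@@H](Oc1c(I)cc(C=O)cc1OC)c1ccc(O[Si](C)(C)C(C)(C)C)c(OC)c1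
F4 | step 4 | (2R,3S)-2-(4-{[tert-butyl(dimethyl)silyl]oxy}-3-methoxyphenyl)-7-methoxy-3-{[(2,2,6,6-tetramethylpiperidin-1-yl)oxy]methyl}-2,3-dihydro-1-benzofuran-5-carbaldehyde | COc1cc([C@@H]2Oc3c(OC)cc(C=O)cc3[C@H]2CON4C(C)(C)CCCC4(C)C)ccc1O[Si](C)(C)C(C)(C)C
F5 | step 4 | (2R,3S)-2-(4-{[tert-butyl(dimethyl)silyl]oxy}-3-methoxyphenyl)-3-(hydroxymethyl)-7-methoxy-2,3-dihydro-1-benzofuran-5-carbaldehyde | COc1cc([C@@H]2Oc3c(OC)cc(C=O)cc3[C@H]2CO)ccc1O[Si](C)(C)C(C)(C)C
F6 | step 5 | (4-{[tert-butyl(dimethyl)silyl]oxy}-3-methoxyphenyl)methanol | OCc1ccc(O[Si](C)(C)C(C)(C)C)c(OC)c1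
F7 | step 5 | 4-[(4-{[tert-butyl(dimethyl)silyl]oxy}-3-methoxyphenyl)methoxy]-3-iodo-5-methoxybenzaldehyde | COc1cc(C=O)cc(I)c1OCc1ccc(O[Si](C)(C)C(C)(C)C)c(OC)c1
F8 | step 5 | methyl 2-diazo-2-{2-[(4-{[tert-butyl(dimethyl)silyl]oxy}-3-methoxyphenyl)methoxy]-5-formyl-3-methoxyphenyl}acetate | COC(=O)C(=[N+]=[N-])c1cc(C=O)cc(OC)c1OCc1ccc(O[Si](C)(C)C(C)(C)C)c(OC)c1
F9 | step 5 | methyl (2R,3S)-2-(4-{[tert-butyl(dimethyl)silyl]oxy}-3-methoxyphenyl)-5-formyl-7-methoxy-2,3-dihydro-1-benzofuran-3-carboxylate (cis) | COc1cc([C@@H]2Oc3c(OC)cc(C=O)cc3[C@@H]2C(=O)OC)ccc1O[Si](C)(C)C(C)(C)C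
F10 | step 5 | methyl (2R,3R)-2-(4-{[tert-butyl(dimethyl)silyl]oxy}-3-methoxyphenyl)-5-formyl-7-methoxy-2,3-dihydro-1-benzofuran-3-carboxylate (trans) | COc1cc([C@@H]2Oc3c(OC)cc(C=O)cc3[C@H]2C(=O)OC)ccc1O[Si](C)(C)C(C)(C)C
F11 | step 5 | [(2R,3S)-2-(4-{[tert-butyl(dimethyl)silyl]oxy}-3-methoxyphenyl)-7-methoxy-2,3-dihydro-1-benzofuran-3,5-diyl]dimethanol | COc1cc([C@@H]2Oc3c(OC)cc(CO)cc3[C@H]2CO)ccc1O[Si](C)(C)C(C)(C)C
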